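Add Z and X at the last reading of each run. This pool, counted as the fraction left of the Z charged, is the one balance you can read directly.

| setting | noon | winter | Tuesday's | Saturday's | Monday's | Sunday's | Wednesday's |
|---|---|---|---|---|---|---|---|
| Z | 0.80 M | 0.80 M | 0.80 M | 0.80 M | 0.80 M | 0.80 M | 0.80 M |
| L | 0.069 M | 1 M | 0.0500 M | 0.100 M | 0.200 M | 0.400 M | 0.800 M |
| remark | run made earlier | run made earlier |  |  |  |  |  |
| time |  |  | 20 h | 20 h | 20 h | 20 h | 20 h |

- noon (time / h: X / %, Z / %): 1.33: 18, 83; 4.00: 31, 65; 6.00: 38, 56; 10.0: 41, 46; 15.0: 39, 39
- winter (time / h: X / %, Z / %): 1.00: 11, 87; 2.00: 20, 77; 4.00: 31, 59; 8.00: 36, 48; 15.0: 37, 34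

(scatter of a reading: 1.5 percentage points)

- percent here means Z units held: one X or D counts as two
- percent here means Z units held: one Q counts as three
- steps that have been proposed: 2 Z <-> X; X <-> D; Z + X -> Q; Z + L -> G
- "hardly changes" means that all values lie within two and a half points (for a concentration: within two and a half percent of the largest)

* [X] at the end for Tuesday's, Saturday's, Monday's, Sunday's, Wednesday's, in this order
* the shape of the row from first to last (rises all the way / falls all the way / hardly changes / falls, then rises / rises, then falls)

You can order the flask as a ladder of time scales. On the fastest rung, Z pairs into X. Taken as second order, the first noon reading gives Z a half-life of 6.49 h. This is shorter than the time asked, so by the end X should follow the pool: noon X reads 41% at 10.0 h and 39% at 15.0 h.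

On the next rung the pool itself leaks. The noon run holds 78.0% at 15.0 h, which gives a lifetime of

t_p = 60.4 h

The winter run holds 71.0%. That is 7 percentage points lower, with a scatter of 3 points on the difference. Working with fractions left gives

s = ln(noon pool / winter pool) / (Δ[L] · t) = 0.00673 /M/h

Call s the L toll, the fraction of the pool lost per hour per molar of L. Multiplied by [L], it is a pseudo-first-order constant. The slowest rung is this toll, with a lifetime at Wednesday's [L] of 186 h, longer than the other two. It is the term of this reckoning that carries [L], so the fall along the row is reckoned from it.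

My own reckoning carries the noon X forward to Tuesday's flask at the time asked:

[X] = 0.144 M

Wednesday's stands at exp(−s·Δ[L]·t) = 0.904 of that, or 0.130 M, so the row falls all the way.

The forecast gives 0.146 M, 0.145 M, 0.144 M, 0.141 M, 0.136 M, a row that falls all the way, with a last-to-first ratio of 0.932, gentler than mine, on the ground “so Z + L → G is slow”.

The flasks give 0.151 M, 0.150 M, 0.148 M, 0.145 M, 0.138 M: the row falls all the way.

    2 Z ⇌ X (K = 2.73 /M, k = 0.0940 /M/h)
    X ⇌ D (K = 1.41, k = 0.0376 /h)
    Z + X → Q (k = 0.0151 /M/h)
    Z + L → G (k = 0.0110 /M/h)

In Tuesday's flask the turnover of Z into X had its midpoint at 3.27 h, and at 3.27 h X was made 4.76 times faster than it was used up; by 20.0 h that ratio had dropped to 0.514, with D at 21.0% and Q at 6.05%. In Wednesday's flask G grew throughout, reaching 8.28% against Tuesday's 0.539%, and the row's last-to-first ratio came to 0.914 against the toll's 0.904. For Sunday's flask the toll gives 0.954, and its [X] stands at 0.960 of Tuesday's.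

The readings are simulated with made-up constants; the scatter is artificial.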